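**Strategy**

The route rests on forming the bond between C2 of pyran ring C and the ipso carbon of ring B. In the key step an enantiopure (3R)-chroman-2,3-diol, a lactol used as its anomeric mixture, meets a 3,5-bis(silyloxy)-4-methoxyphenylboronic acid: ionisation at the O1–C2 acetal carbon gives an oxocarbenium ion, and boron bound to the C3 oxygen hands ring B to the same face of C2. One operation should thus make the C2–aryl bond, set C2 and funnel both anomers into the 2,3-cis flavan-3-ol. The step exploits the C3 oxygen next to the acetal carbon C2 in ring C. C3 is set by proline-catalysed aminoxylation; esterification with silylated ferulic acid and desilylation complete the synthesis.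

Key step: step 7

Remark: lactols 4, 5, 6 and 11 are mixtures of anomers at C2, so C2 is left undefined in their SMILES; the target is taken as the (2R,3R) 2,3-cis flavan-3-ol with an (E) ester, as drawn.

**Route**

Step 1
Reactants: 1 5,7-dihydroxycoumarin
Product: 2 5,7-bis(tert-butyldimethylsilyloxy)coumarin
Conditions: TBSCl (2.4 equiv), imidazole, DMF, rt
Reagents that add atoms: tert-butyldimethylsilyl chloride, CC(C)(C)[Si](C)(C)Cl
Why: Imidazole-promoted silyl ether formation at both phenols; the lactone is untouched and the silyl ethers can be removed at the end without touching the cinnamate double bond.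

Step 2
Reactants: 2 5,7-bis(tert-butyldimethylsilyloxy)coumarin
Product: 3 5,7-bis(tert-butyldimethylsilyloxy)chroman-2-one
Conditions: H2 (3 atm), Pd/C, EtOAc, rt
Reagents that add atoms: none
Why: Heterogeneous catalytic hydrogenation of the conjugated C3=C4 bond of a coumarin; aryl silyl ethers and the lactone carbonyl should survive.

Step 3
Reactants: 3 5,7-bis(tert-butyldimethylsilyloxy)chroman-2-one
Product: 4 5,7-bis(tert-butyldimethylsilyloxy)chroman-2-ol
Conditions: i-Bu2AlH (1.1 equiv), CH2Cl2, −78 °C; then aq. KNaC4H4O6 (Rochelle salt)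
Reagents that add atoms: none
Why: Partial reduction of a lactone to the lactol by i-Bu2AlH, the tetrahedral aluminium alkoxide persisting at low temperature until work-up; the anomeric centre forms as a mixture, which does not matter.

Step 4
Reactants: 4 5,7-bis(tert-butyldimethylsilyloxy)chroman-2-ol
Product: 6 (3R)-5,7-bis(tert-butyldimethylsilyloxy)chroman-2,3-diol, via aminoxy lactol 5 (not isolated)
Conditions: PhNO (1.0 equiv), L-proline (20 mol %), MeCN, −20 °C; then silica plug, H2 (1 atm), Pd/C, EtOAc, rt; dilute citric acid wash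
Reagents that add atoms: nitrosobenzene, O=Nc1ccccc1
Why: Proline-catalysed alpha-aminoxylation through the enamine of the open hydroxy-aldehyde form of 4, the carboxylic acid of L-proline directing O-attack of nitrosobenzene to the face that gives (R) at C3, followed by hydrogenolysis of the weak N–O bond and reclosure to the lactol.

Step 5
Reactants: 7 2-methoxyresorcinol
Product: 8 2,6-bis(tert-butyldimethylsilyloxy)anisole
Conditions: TBSCl (2.4 equiv), imidazole, DMF, rt
Reagents that add atoms: tert-butyldimethylsilyl chloride, CC(C)(C)[Si](C)(C)Cl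
Why: Imidazole-promoted silylation of both phenols, which masks the ring positions ortho and para to oxygen against later electrophiles.

Step 6
Reactants: 8 2,6-bis(tert-butyldimethylsilyloxy)anisole
Product: 10 [3,5-bis(tert-butyldimethylsilyloxy)-4-methoxyphenyl]boronic acid, via pinacol boronate 9 (not isolated)
Conditions: B2pin2 (1.0 equiv), [Ir(OMe)(cod)]2 (1.5 mol %), 4,4'-di-tert-butyl-2,2'-bipyridine (3 mol %), THF, 80 °C; then NaIO4, NH4OAc, acetone/H2O, rt
Reagents that add atoms: bis(pinacolato)diboron, CC1(C)OB(B2OC(C)(C)C(C)(C)O2)OC1(C)C; water, O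
Why: Iridium-catalysed C–H borylation is sterically controlled and should occur only at the one C–H bond without an ortho substituent (para to OMe), and periodate cleavage of the released pinacol drives hydrolysis of the pinacol ester to the boronic acid.

Step 7
Reactants: 6 (3R)-5,7-bis(tert-butyldimethylsilyloxy)chroman-2,3-diol and 10 [3,5-bis(tert-butyldimethylsilyloxy)-4-methoxyphenyl]boronic acid
Product: 12 (2R,3R)-5,7-bis(tert-butyldimethylsilyloxy)-2-[3,5-bis(tert-butyldimethylsilyloxy)-4-methoxyphenyl]chroman-3-ol, via boronic half ester 11 (not isolated)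
Conditions: 10 (1.5 equiv), 4 Å MS, CH2Cl2, rt; then BF3·OEt2 (20 mol %), CH2Cl2/(CF3)2CHOH 4:1, −40 → 0 °C, 0.02 M; aq. NaHCO3
Reagents that add atoms: none
Why: Proposed new method: the C3 hydroxyl of 6 condenses with boronic acid 10 to half ester 11, acid-promoted loss of the anomeric hydroxyl from either anomer gives the planar O1=C2 oxocarbenium ion, and the tetracoordinate borate on O3 shifts its aryl group from boron to C2 through a five-membered cyclic transition state (C2, C3, O3, B, ipso carbon), the O3–B bond being hydrolysed on work-up. The closest known reaction types are the Petasis borono-Mannich reaction of alpha-hydroxy aldehydes, the hydroxyl-directed cis addition of aryl boronates to cyclic N-acyliminium ions and the Lewis-acid-promoted addition of aryl boronates to chromene acetals; their combination on a 3-hydroxychroman-2-yl cation is untested. No ring is closed. The new stereocenter C2 is controlled by the existing C3 stereocenter: because boron is tied to O3, the aryl group can only reach the face of C2 that carries O3, so both anomers of 6 should converge on the 2,3-cis (2R,3R) product. The step needs cis over trans selectivity, which the tether secures, and aryl transfer in preference to attack by the electron-rich ring A of a second molecule or a 1,2-hydride shift to the chroman-3-one, which high dilution, low temperature and the intramolecular delivery should secure. The ipso carbon of 10 is activated by the para methoxy group, as in the anisylboronic acids that are the best aryl donors in Petasis reactions.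

Step 8
Reactants: 13 (E)-ferulic acid
Product: 15 (E)-4-O-(tert-butyldimethylsilyl)ferulic acid, via silyl ester 14 (not isolated)
Conditions: TBSCl (2.3 equiv), imidazole, DMF, rt; then AcOH/THF/H2O, rt
Reagents that add atoms: tert-butyldimethylsilyl chloride, CC(C)(C)[Si](C)(C)Cl
Why: Silylation of both acidic OH groups followed by selective hydrolysis of the labile silyl ester, which leaves the aryl silyl ether in place.

Step 9
Reactants: 12 (2R,3R)-5,7-bis(tert-butyldimethylsilyloxy)-2-[3,5-bis(tert-butyldimethylsilyloxy)-4-methoxyphenyl]chroman-3-ol and 15 (E)-4-O-(tert-butyldimethylsilyl)ferulic acid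
Product: 16 (2R,3R)-5,7-bis(tert-butyldimethylsilyloxy)-2-[3,5-bis(tert-butyldimethylsilyloxy)-4-methoxyphenyl]chroman-3-yl (E)-3-[4-(tert-butyldimethylsilyloxy)-3-methoxyphenyl]acrylate
Conditions: DCC (1.5 equiv), DMAP (0.3 equiv), CH2Cl2, 0 °C → rt
Reagents that add atoms: none
Why: Steglich esterification (carbodiimide activation with DMAP acyl transfer); only the O–H bond of the C3 alcohol reacts, so both stereocenters and the (E) alkene are retained.

Step 10
Reactants: 16 the fully silylated ester
Product: 17 4'-O-methylepigallocatechin-3-O-ferulate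
Conditions: Bu4NF (6 equiv), AcOH (6 equiv), THF, 0 °C → rt
Reagents that add atoms: none
Why: Fluoride-induced cleavage of the five aryl silyl ethers, buffered with acetic acid so that each phenoxide is protonated at once and neither the cinnamate ester nor the base-sensitive C2 centre is exposed to base.

**Compound list**

1 | 5,7-dihydroxycoumarin | O=C1C=Cc2c(O)cc(O)cc2O1 | starting material
2 | 5,7-bis(tert-butyldimethylsilyloxy)coumarin | O=C1C=Cc2c(O[Si](C)(C)C(C)(C)C)cc(O[Si](C)(C)C(C)(C)C)cc2O1 | intermediate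
3 | 5,7-bis(tert-butyldimethylsilyloxy)chroman-2-one | O=C1CCc2c(O[Si](C)(C)C(C)(C)C)cc(O[Si](C)(C)C(C)(C)C)cc2O1 | intermediate
4 | 5,7-bis(tert-butyldimethylsilyloxy)chroman-2-ol (anomeric mixture) | OC1CCc2c(O[Si](C)(C)C(C)(C)C)cc(O[Si](C)(C)C(C)(C)C)cc2O1 | intermediate
5 | (3R)-3-(N-phenylaminooxy)-5,7-bis(tert-butyldimethylsilyloxy)chroman-2-ol (anomeric mixture, not isolated) | c1ccccc1NO[C@@H]1Cc2c(O[Si](C)(C)C(C)(C)C)cc(O[Si](C)(C)C(C)(C)C)cc2OC1O | intermediate
6 | (3R)-5,7-bis(tert-butyldimethylsilyloxy)chroman-2,3-diol (anomeric mixture) | O[C@@H]1Cc2c(O[Si](C)(C)C(C)(C)C)cc(O[Si](C)(C)C(C)(C)C)cc2OC1O | intermediate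
7 | 2-methoxyresorcinol | COc1c(O)cccc1O | starting material
8 | 2,6-bis(tert-butyldimethylsilyloxy)anisole | COc1c(O[Si](C)(C)C(C)(C)C)cccc1O[Si](C)(C)C(C)(C)C | intermediate
9 | 2-[3,5-bis(tert-butyldimethylsilyloxy)-4-methoxyphenyl]-4,4,5,5-tetramethyl-1,3,2-dioxaborolane (not isolated) | COc1c(O[Si](C)(C)C(C)(C)C)cc(B2OC(C)(C)C(C)(C)O2)cc1O[Si](C)(C)C(C)(C)C | intermediate
10 | [3,5-bis(tert-butyldimethylsilyloxy)-4-methoxyphenyl]boronic acid | COc1c(O[Si](C)(C)C(C)(C)C)cc(B(O)O)cc1O[Si](C)(C)C(C)(C)C | intermediate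
11 | boronic half ester of 10 on O3 of lactol 6 (anomeric mixture, not isolated) | COc1c(O[Si](C)(C)C(C)(C)C)cc(B(O)O[C@@H]2Cc3c(O[Si](C)(C)C(C)(C)C)cc(O[Si](C)(C)C(C)(C)C)cc3OC2O)cc1O[Si](C)(C)C(C)(C)C | intermediate
12 | (2R,3R)-5,7-bis(tert-butyldimethylsilyloxy)-2-[3,5-bis(tert-butyldimethylsilyloxy)-4-methoxyphenyl]chroman-3-ol | O[C@@H]1Cc2c(O[Si](C)(C)C(C)(C)C)cc(O[Si](C)(C)C(C)(C)C)cc2O[C@@H]1c1cc(O[Si](C)(C)C(C)(C)C)c(OC)c(O[Si](C)(C)C(C)(C)C)c1 | intermediate
13 | (E)-ferulic acid | COc1cc(/C=C/C(=O)O)ccc1O | starting material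
14 | tert-butyldimethylsilyl (E)-4-O-(tert-butyldimethylsilyl)ferulate (not isolated) | COc1cc(/C=C/C(=O)O[Si](C)(C)C(C)(C)C)ccc1O[Si](C)(C)C(C)(C)C | intermediate
15 | (E)-4-O-(tert-butyldimethylsilyl)ferulic acid | COc1cc(/C=C/C(=O)O)ccc1O[Si](C)(C)C(C)(C)C | intermediate
16 | (2R,3R)-5,7-bis(tert-butyldimethylsilyloxy)-2-[3,5-bis(tert-butyldimethylsilyloxy)-4-methoxyphenyl]chroman-3-yl (E)-3-[4-(tert-butyldimethylsilyloxy)-3-methoxyphenyl]acrylate | COc1cc(/C=C/C(=O)O[C@@H]2Cc3c(O[Si](C)(C)C(C)(C)C)cc(O[Si](C)(C)C(C)(C)C)cc3O[C@@H]2c2cc(O[Si](C)(C)C(C)(C)C)c(OC)c(O[Si](C)(C)C(C)(C)C)c2)ccc1O[Si](C)(C)C(C)(C)C | intermediate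
17 | 4'-O-methylepigallocatechin-3-O-ferulate | COc1cc(/C=C/C(=O)O[C@@H]2Cc3c(O)cc(O)cc3O[C@@H]2c2cc(O)c(OC)c(O)c2)ccc1O | target

**Totals**

Total step count: 10.
Longest linear sequence: 7 steps (steps 1, 2, 3, 4, 7, 9, 10).

**Steps most likely to fail**

1. Step 7 (proposed new method). The aryl shift from boron may be too slow to outpace other fates of the oxocarbenium ion: intermolecular attack by ring A of a second molecule, hydride shift or enolisation towards the chroman-3-one, and protodeboronation of the electron-rich boronic acid. The fallback uses known chemistry, sets out from coumarin 2 and boronic acid 10, and returns at 12. Reduction of 2 with i-Bu2AlH (CH2Cl2, −78 °C) should give 5,7-bis(tert-butyldimethylsilyloxy)-2H-chromen-2-ol F1, and EtOH with pyridinium p-toluenesulfonate its ethyl acetal, 2-ethoxy-5,7-bis(tert-butyldimethylsilyloxy)-2H-chromene F2. Boronic acid 10 is esterified with EtOH over 4 Å MS to diethyl [3,5-bis(tert-butyldimethylsilyloxy)-4-methoxyphenyl]boronate F3. Enantioselective addition of F3 to the benzopyrylium ion from F2, under a chiral tartaric-acid-derived diol amide with Yb(OTf)3 (both catalytic, catalyst enantiomer chosen for the (S) product), forms the same C2–aryl bond and should give (S)-5,7-bis(tert-butyldimethylsilyloxy)-2-[3,5-bis(tert-butyldimethylsilyloxy)-4-methoxyphenyl]-2H-chromene F4. Hydroboration anti to the aryl group (BH3·THF; NaBO3·4H2O) should give the 2,3-trans alcohol, (2R,3S)-5,7-bis(tert-butyldimethylsilyloxy)-2-[3,5-bis(tert-butyldimethylsilyloxy)-4-methoxyphenyl]chroman-3-ol F5. Dess–Martin oxidation then gives (2R)-5,7-bis(tert-butyldimethylsilyloxy)-2-[3,5-bis(tert-butyldimethylsilyloxy)-4-methoxyphenyl]chroman-3-one F6. Reduction with LiBH(s-Bu)3 (THF, −78 °C), hydride entering anti to the aryl group, should give the cis alcohol 12.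

2. Step 4. The lactol may release too little open-chain aldehyde for efficient enamine formation, nitrosobenzene may attack the electron-rich free phenol, and the aniline set free may condense with the hydroxy lactol. The fallback moves the oxygenation to the lactone oxidation level; it sets out from 3 and returns at 6. Deprotonation of 3 with KN(SiMe3)2 (THF, −78 °C) and oxidation of the enolate with (camphorsulfonyl)oxaziridine (the reagent enantiomer matched to the (R) alcohol in a trial run) should give (3R)-3-hydroxy-5,7-bis(tert-butyldimethylsilyloxy)chroman-2-one F7. Partial reduction with i-Bu2AlH at −78 °C then gives 6.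

3. Step 10. Fivefold desilylation may stall at partly silylated stages, and prolonged contact with fluoride may bring ester cleavage, epimerisation at C2 or air oxidation of the freed polyphenol. The fallback exchanges the protecting groups before release; it sets out from 16 and returns at 17. Treatment of 16 with Bu4NF in the presence of Ac2O (THF, 0 °C) traps each phenoxide as its acetate and should give the stable, purifiable (2R,3R)-5,7-diacetoxy-2-(3,5-diacetoxy-4-methoxyphenyl)chroman-3-yl (E)-3-(4-acetoxy-3-methoxyphenyl)acrylate F8. NH4OAc in aqueous MeOH at rt then removes the five phenolic acetates under near-neutral conditions, leaving the alkyl cinnamate ester, and gives 17.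

**Further compounds**

F1 | step 7 | 5,7-bis(tert-butyldimethylsilyloxy)-2H-chromen-2-ol | OC1C=Cc2c(O[Si](C)(C)C(C)(C)C)cc(O[Si](C)(C)C(C)(C)C)cc2O1
F2 | step 7 | 2-ethoxy-5,7-bis(tert-butyldimethylsilyloxy)-2H-chromene | CCOC1C=Cc2c(O[Si](C)(C)C(C)(C)C)cc(O[Si](C)(C)C(C)(C)C)cc2O1
F3 | step 7 | diethyl [3,5-bis(tert-butyldimethylsilyloxy)-4-methoxyphenyl]boronate | CCOB(OCC)c1cc(O[Si](C)(C)C(C)(C)C)c(OC)c(O[Si](C)(C)C(C)(C)C)c1
F4 | step 7 | (S)-5,7-bis(tert-butyldimethylsilyloxy)-2-[3,5-bis(tert-butyldimethylsilyloxy)-4-methoxyphenyl]-2H-chromene | C1=Cc2c(O[Si](C)(C)C(C)(C)C)cc(O[Si](C)(C)C(C)(C)C)cc2O[C@@H]1c1cc(O[Si](C)(C)C(C)(C)C)c(OC)c(O[Si](C)(C)C(C)(C)C)c1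
F5 | step 7 | (2R,3S)-5,7-bis(tert-butyldimethylsilyloxy)-2-[3,5-bis(tert-butyldimethylsilyloxy)-4-methoxyphenyl]chroman-3-ol | O[C@H]1Cc2c(O[Si](C)(C)C(C)(C)C)cc(O[Si](C)(C)C(C)(C)C)cc2O[C@@H]1c1cc(O[Si](C)(C)C(C)(C)C)c(OC)c(O[Si](C)(C)C(C)(C)C)c1
F6 | step 7 | (2R)-5,7-bis(tert-butyldimethylsilyloxy)-2-[3,5-bis(tert-butyldimethylsilyloxy)-4-methoxyphenyl]chroman-3-one | O=C1Cc2c(O[Si](C)(C)C(C)(C)C)cc(O[Si](C)(C)C(C)(C)C)cc2O[C@@H]1c1cc(O[Si](C)(C)C(C)(C)C)c(OC)c(O[Si](C)(C)C(C)(C)C)c1
F7 | step 4 | (3R)-3-hydroxy-5,7-bis(tert-butyldimethylsilyloxy)chroman-2-one | O[C@@H]1Cc2c(O[Si](C)(C)C(C)(C)C)cc(O[Si](C)(C)C(C)(C)C)cc2OC1=O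
F8 | step 10 | (2R,3R)-5,7-diacetoxy-2-(3,5-diacetoxy-4-methoxyphenyl)chroman-3-yl (E)-3-(4-acetoxy-3-methoxyphenyl)acrylate | COc1cc(/C=C/C(=O)O[C@@H]2Cc3c(OC(C)=O)cc(OC(C)=O)cc3O[C@@H]2c2cc(OC(C)=O)c(OC)c(OC(C)=O)c2)ccc1OC(C)=O
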